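The route rests on cutting the C4–C5 bond of the cyclohexenone ring (C1 carbonyl, C5 carbinol). The homoallylic alcohol array O–C5–C4–C3=C2 is the retron of a [2,3]-Wittig shift, and O–C5–C6–C1–C2 is the ring oxygen, C1, C2, C3 and C4 of a 2-deoxy-D-ribofuranose. The key step therefore lets a 2-lithio-2-nonadecyl-5-vinyltetrahydrofuran, generated from its anomeric phenylthio ketal, rearrange: in one operation the C4–C5 bond forms, the oxacycle becomes the carbocycle, the alkene moves into the ring and the sugar C4 centre fixes the C5 configuration. The precursor carries the future carbonyl oxygen as a TIPS ether trans to the vinyl group.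

Key step: step 9

Remarks on the chemistry
- Locants: oxolane compounds are numbered O1, C2 (anomeric carbon, sugar C1), C3, C4 (silyloxy, sugar C3), C5 (vinyl-bearing, sugar C4).
- Precursor design: the oxygen on C4 is protected as a triisopropylsilyl ether and not as a smaller silyl ether. In organolithium 12 this oxygen stands 1,3 to the carbanion, a geometry open to 1,4 O→C silyl transfer, and in the ring-opened alkoxide of step 7 it is vicinal to an alkoxide. A small silyl group could migrate in both cases; the bulky one should not, and it also tolerates BF3·OEt2.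
- Stereochemical bookkeeping: C–C bond formation on the vinyl face of the (4S,5R)-oxolane gives the (1S,5S)-cyclohexenol (hydroxyl cis to silyloxy) and, after oxidation, the (S)-enone, which is the target. The silyloxy centre stays until step 11, so any leak at the vinyl-bearing carbon (steps 5 and 6) or at the carbinol (step 9) appears as a separable diastereomer of 7, 13 or 14. Compound 14 must be diastereomerically pure before step 11, because the oxidation would turn a diastereomer into the enantiomer.
- Assumption: 10, 11 and 12 are mixtures at C2, which is therefore left undefined in their SMILES.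

Step 1
Reactants: 1 2-deoxy-D-ribose
Product: 2 2-deoxy-D-ribono-1,4-lactone [(4S,5R)-4-hydroxy-5-(hydroxymethyl)oxolan-2-one]
Conditions: Br2, H2O, rt, dark, 3–5 d; excess Br2 purged, acid removed on a weakly basic resin
Reagents that add atoms: none
Why: Bromine-water oxidation of an aldose to its aldonolactone acts only on the hemiacetal carbon and gives the five-membered lactone of the 2-deoxy sugar, so neither stereocentre is touched.

Step 2
Reactants: 2 2-deoxy-D-ribono-1,4-lactone
Product: 3 (4S,5R)-5-[(tert-butyldimethylsilyloxy)methyl]-4-hydroxyoxolan-2-one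
Conditions: TBSCl (1.05 equiv), imidazole, DMF, −20 → 0 °C
Reagents that add atoms: tert-butyldimethylsilyl chloride, CC(C)(C)[Si](C)(C)Cl
Why: Imidazole-mediated silyl ether formation with one equivalent of the chloride at low temperature should select the unhindered primary hydroxyl over the ring secondary hydroxyl.

Step 3
Reactants: 3 (4S,5R)-5-[(tert-butyldimethylsilyloxy)methyl]-4-hydroxyoxolan-2-one
Product: 4 (4S,5R)-5-[(tert-butyldimethylsilyloxy)methyl]-4-(triisopropylsilyloxy)oxolan-2-one
Conditions: TIPSOTf, 2,6-lutidine, CH2Cl2, 0 °C → rt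
Reagents that add atoms: triisopropylsilyl trifluoromethanesulfonate, CC(C)[Si](OS(=O)(=O)C(F)(F)F)(C(C)C)C(C)C
Why: Silylation with a silyl triflate and a hindered pyridine base caps the secondary hydroxyl without enolising the lactone, and installs the bulky ether that the later organolithium steps require.

Step 4
Reactants: 4 (4S,5R)-5-[(tert-butyldimethylsilyloxy)methyl]-4-(triisopropylsilyloxy)oxolan-2-one
Product: 5 (4S,5R)-5-(hydroxymethyl)-4-(triisopropylsilyloxy)oxolan-2-one
Conditions: HF·pyridine, pyridine, THF, 0 °C
Reagents that add atoms: none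
Why: Buffered fluoride desilylation should remove the primary tert-butyldimethylsilyl ether much faster than the hindered secondary triisopropylsilyl ether and leaves the lactone intact.

Step 5
Reactants: 5 (4S,5R)-5-(hydroxymethyl)-4-(triisopropylsilyloxy)oxolan-2-one
Product: 6 (2S,3S)-5-oxo-3-(triisopropylsilyloxy)oxolane-2-carbaldehyde
Conditions: Dess–Martin periodinane, NaHCO3, CH2Cl2, 0 °C → rt; crude aldehyde dried azeotropically and used at once
Reagents that add atoms: none
Why: Dess–Martin oxidation converts the primary alcohol into the aldehyde under near-neutral conditions, so the α-oxygenated stereocentre should not epimerise and the β-silyloxy group should not be eliminated.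

Step 6
Reactants: 6 (2S,3S)-5-oxo-3-(triisopropylsilyloxy)oxolane-2-carbaldehyde
Product: 7 (4S,5R)-5-ethenyl-4-(triisopropylsilyloxy)oxolan-2-one
Conditions: Zn, CH2Br2, TiCl4 (reagent pre-formed in THF at 0 °C), CH2Cl2, 0 °C → rt
Reagents that add atoms: dibromomethane, BrCBr
Why: Takai–Lombardo methylenation uses a non-basic gem-dimetallic reagent that olefinates aldehydes in the presence of lactones and is not expected to epimerise the adjacent C5 centre, on which the final configuration depends.

Step 7
Reactants: 7 (4S,5R)-5-ethenyl-4-(triisopropylsilyloxy)oxolan-2-one; 8 1-bromononadecane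
Product: 10 (4S,5R)-5-ethenyl-2-nonadecyl-4-(triisopropylsilyloxy)oxolan-2-ol (anomeric mixture), via nonadecyllithium 9 (not isolated)
Conditions: 8, Li (1% Na, 2.2 equiv), Et2O, 0 °C → rt, titrate; then 9 (1.2 equiv) added to 7, THF, −78 °C; AcOH, −78 °C
Reagents that add atoms: none
Why: Reductive metalation of the primary bromide with lithium metal gives the alkyllithium, whose nucleophilic acyl addition to the γ-lactone at −78 °C should stop at the lithium hemiketal, so one chain is added and the new anomeric centre needs no control.

Step 8
Reactants: 10 (4S,5R)-5-ethenyl-2-nonadecyl-4-(triisopropylsilyloxy)oxolan-2-ol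
Product: 11 (4S,5R)-5-ethenyl-2-nonadecyl-2-(phenylsulfanyl)-4-(triisopropylsilyloxy)oxolane (both anomers)
Conditions: PhSH (5 equiv), BF3·OEt2 (1.1 equiv), 4 Å sieves, CH2Cl2, −78 °C, dark, argon; Et3N at −78 °C; cold 1 M NaOH wash; Et3N-deactivated SiO2
Reagents that add atoms: thiophenol, Sc1ccccc1
Why: Lewis acid-promoted thioketalisation (thioglycosidation of a ketose) passes through the tertiary furanosyl oxocarbenium ion, which the soft thiol should trap at −78 °C faster than the ion loses a proton, and either anomer serves.

Step 9
Reactants: 11 (4S,5R)-5-ethenyl-2-nonadecyl-2-(phenylsulfanyl)-4-(triisopropylsilyloxy)oxolane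
Product: 13 (1S,5S)-1-nonadecyl-5-(triisopropylsilyloxy)cyclohex-3-en-1-ol, via 2-lithiotetrahydrofuran 12 (not isolated)
Conditions: lithium 4,4'-di-tert-butylbiphenylide (LiDBB, 2.2 equiv), THF, −78 °C; then −78 → −40 °C if needed; NH4Cl aq
Reagents that add atoms: none
Why: Proposed new method: two electron transfers from LiDBB cleave the C2–S bond of either anomer of 11 through the rapidly inverting anomeric radical to the tertiary α-alkoxy organolithium 12, whose carbanion carbon C2 bonds to the vinyl terminus on the vinyl-bearing face while the allylic C5–O1 bond breaks, a concerted [2,3]-Wittig shift through a five-membered envelope (C2, O1, C5 and both vinyl carbons) held in a 7-oxabicyclo[2.2.1]heptane-like array and driven by the change from a tertiary carbanion to an alkoxide. The closest known reaction type is the [2,3]-Wittig rearrangement of acyclic allyl α-lithioalkyl ethers generated by reductive lithiation of O,S-acetals, which has not been shown with the carbanion and the allylic carbon as members of one five-membered ring, where it becomes a ring expansion to a carbocycle. The cyclohexene closes by this sigmatropic shift in a formally 6-endo-trig, SN2'-like sense, with both vinyl carbons taken into the ring and the new, necessarily cis, C=C between the old C5 and the inner vinyl carbon. The one new stereocentre, the carbinol carbon, is controlled by the (5R) centre of the oxolane: the two-carbon tether reaches C2 only on the face that carries it, so the hydroxyl ends up cis to the silyloxy group and the centre is (1S), whichever anomer of 11 or epimer of 12 is involved (an epimer with lithium on the unreactive face must invert first). The step needs the [2,3]-shift to win over β-elimination, [1,2]-shift, 1,4 O→C silyl transfer, [3+2] cycloreversion of the lithiated oxolane and cleavage of the allylic ether by excess reductant; the 2-deoxy pattern leaves no β-leaving group, the [1,2]-product would be a cyclobutane, the triisopropylsilyl group resists transfer, and generation with two equivalents of LiDBB at −78 °C keeps the last two pathways slow.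

Step 10
Reactants: 13 (1S,5S)-1-nonadecyl-5-(triisopropylsilyloxy)cyclohex-3-en-1-ol
Product: 14 (1S,3S)-1-nonadecylcyclohex-4-ene-1,3-diol
Conditions: Bu4NF, THF, rt
Reagents that add atoms: none
Why: Fluoride-mediated silyl ether cleavage frees the allylic hydroxyl under conditions that neither dehydrate the tertiary alcohol nor move the alkene; the cis diol is checked for diastereomeric purity here.

Step 11
Reactants: 14 (1S,3S)-1-nonadecylcyclohex-4-ene-1,3-diol
Product: 15 (S)-5-hydroxy-5-nonadecylcyclohex-2-en-1-one (target)
Conditions: MnO2 (activated, excess), CH2Cl2, rt; filter through Celite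
Reagents that add atoms: none
Why: Manganese dioxide allylic oxidation acts only on the secondary allylic alcohol, cannot oxidise the tertiary alcohol, and is neutral, so the β-hydroxy enone should not dehydrate to a phenol and the C5 centre set in step 9 is untouched.

Compound list
1 | 2-deoxy-D-ribose | O=CC[C@H](O)[C@H](O)CO | starting material
2 | 2-deoxy-D-ribono-1,4-lactone, (4S,5R)-4-hydroxy-5-(hydroxymethyl)oxolan-2-one | O=C1C[C@H](O)[C@@H](CO)O1 | intermediate
3 | (4S,5R)-5-[(tert-butyldimethylsilyloxy)methyl]-4-hydroxyoxolan-2-one | O=C1C[C@H](O)[C@@H](CO[Si](C)(C)C(C)(C)C)O1 | intermediate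
4 | (4S,5R)-5-[(tert-butyldimethylsilyloxy)methyl]-4-(triisopropylsilyloxy)oxolan-2-one | O=C1C[C@H](O[Si](C(C)C)(C(C)C)C(C)C)[C@@H](CO[Si](C)(C)C(C)(C)C)O1 | intermediate
5 | (4S,5R)-5-(hydroxymethyl)-4-(triisopropylsilyloxy)oxolan-2-one | O=C1C[C@H](O[Si](C(C)C)(C(C)C)C(C)C)[C@@H](CO)O1 | intermediate
6 | (2S,3S)-5-oxo-3-(triisopropylsilyloxy)oxolane-2-carbaldehyde | O=C1C[C@H](O[Si](C(C)C)(C(C)C)C(C)C)[C@@H](C=O)O1 | intermediate
7 | (4S,5R)-5-ethenyl-4-(triisopropylsilyloxy)oxolan-2-one | O=C1C[C@H](O[Si](C(C)C)(C(C)C)C(C)C)[C@@H](C=C)O1 | intermediate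
8 | 1-bromononadecane | BrCCCCCCCCCCCCCCCCCCC | starting material
9 | nonadecyllithium (formed in the flask) | [Li]CCCCCCCCCCCCCCCCCCC | intermediate
10 | (4S,5R)-5-ethenyl-2-nonadecyl-4-(triisopropylsilyloxy)oxolan-2-ol, anomeric mixture in equilibrium with the open hydroxy ketone | CCCCCCCCCCCCCCCCCCCC1(O)C[C@H](O[Si](C(C)C)(C(C)C)C(C)C)[C@@H](C=C)O1 | intermediate
11 | (4S,5R)-5-ethenyl-2-nonadecyl-2-(phenylsulfanyl)-4-(triisopropylsilyloxy)oxolane, both anomers | CCCCCCCCCCCCCCCCCCCC1(Sc2ccccc2)C[C@H](O[Si](C(C)C)(C(C)C)C(C)C)[C@@H](C=C)O1 | intermediate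
12 | (4S,5R)-5-ethenyl-2-lithio-2-nonadecyl-4-(triisopropylsilyloxy)oxolane (formed in the flask) | CCCCCCCCCCCCCCCCCCCC1([Li])C[C@H](O[Si](C(C)C)(C(C)C)C(C)C)[C@@H](C=C)O1 | intermediate
13 | (1S,5S)-1-nonadecyl-5-(triisopropylsilyloxy)cyclohex-3-en-1-ol, hydroxyl cis to silyloxy | CCCCCCCCCCCCCCCCCCC[C@]1(O)CC=C[C@@H](O[Si](C(C)C)(C(C)C)C(C)C)C1 | intermediate
14 | (1S,3S)-1-nonadecylcyclohex-4-ene-1,3-diol, cis | CCCCCCCCCCCCCCCCCCC[C@]1(O)CC=C[C@@H](O)C1 | intermediate
15 | (S)-5-hydroxy-5-nonadecylcyclohex-2-en-1-one | CCCCCCCCCCCCCCCCCCC[C@]1(O)CC=CC(=O)C1 | target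

Total step count: 11. Longest linear sequence: 11 steps (1 → 15); bromide 8 joins in step 7, where it is lithiated in the flask.

Steps most likely to fail

1. Step 9 (key step). The tertiary organolithium may not reach the strained bicyclic transition state before other pathways take over. These are protonation by the solvent, [3+2] cycloreversion to a ketone enolate and a silyloxydiene, and C–O homolysis with radical-pair recombination, which would erode the cis relationship. Excess reductant could also cleave the allylic ether.
Fallback (established reactions only): it sets out from hydroxy lactone 5 and returns at cyclohexenol 13. Nonadecyllithium 9 (2.2 equiv, one equivalent being consumed by the free hydroxyl) would be added to 5 at −78 °C to give the 1-C-nonadecyl hemiketal F1. Excess allylmagnesium bromide (THF, 0 °C) would then add to the open hydroxy ketone form of F1 and give the acyclic allyl carbinol triol F2 as both epimers at the new tertiary centre. The terminal 1,2-diol of F2 would be tied up as the cyclic thiocarbonate F3 with 1,1'-thiocarbonyldiimidazole. Corey–Winter elimination (1,3-dimethyl-2-phenyl-1,3,2-diazaphospholidine, 40 °C) would convert it into the terminal alkene of the 1,7-diene F4. Ring-closing metathesis with the second-generation Grubbs catalyst, RuCl2(=CHPh)(PCy3)(SIMes), in CH2Cl2 at 40 °C would close the cyclohexene and deliver 13 together with its C1 epimer F5. The two are diastereomers because the silyloxy centre is still in place, so chromatography should give stereochemically pure 13 at the cost of the unwanted half.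

2. Step 8. Ionisation of the tertiary hemiketal may be followed by loss of a proton and then of the silanol, which aromatises the ring to a 2,5-disubstituted furan. Prolonged exposure could instead give an open-chain dithioketal, and the product may lose thiophenol on silica.
Fallback: it sets out from vinyl lactone 7 and returns at organolithium 12, from which 13 follows as in step 9. Reduction of 7 with i-Bu2AlH (CH2Cl2, −78 °C) would give the lactol F6. PhSH with BF3·OEt2 at −78 °C would convert it into the secondary phenyl thioglycoside F7, which has no alkyl branch at the anomeric carbon and is far less prone to elimination. Oxidation with mCPBA (2.2 equiv, NaHCO3, CH2Cl2, 0 °C) should take the sulfide to the anomeric sulfone F8 faster than it epoxidises the monosubstituted alkene. Deprotonation of F8 (LiN(i-Pr)2, THF, −78 °C) and alkylation of the α-sulfonyl carbanion with bromide 8 (DMPU, −78 → −40 °C) would give the tertiary sulfone F9, so the chain is installed without an oxocarbenium ion at the tertiary stage. F9 would be used without chromatography and treated with LiDBB at −78 °C, where reductive cleavage of the sulfone C–S bond gives the same organolithium 12.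

3. Step 7. Formation of the alkyllithium may be accompanied by Wurtz coupling. The basic reagent may enolise the lactone and expel the β-silyloxy group, or the tetrahedral intermediate may collapse and take up a second equivalent.
Fallback: it sets out from vinyl lactone 7 and returns at hemiketal 10. Aminolysis of 7 with MeNH(OMe)·HCl and Me3Al (CH2Cl2, 0 °C) would open the lactone to the hydroxy Weinreb amide F10. This would be silylated at once (Et3SiCl, imidazole) as the triethylsilyl ether F11 so that it cannot relactonise. Nonadecylmagnesium bromide (from 8 and Mg in THF) would add once, because the chelated tetrahedral intermediate blocks a second addition and the milder Grignard reagent spares the β-silyloxy group, to give the ketone F12. Pyridinium p-toluenesulfonate in MeOH would remove the triethylsilyl group selectively, and the liberated hydroxy ketone would close to 10.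

Further compounds
F1 | step 9 | (4S,5R)-5-(hydroxymethyl)-2-nonadecyl-4-(triisopropylsilyloxy)oxolan-2-ol, anomeric mixture | CCCCCCCCCCCCCCCCCCCC1(O)C[C@H](O[Si](C(C)C)(C(C)C)C(C)C)[C@@H](CO)O1
F2 | step 9 | (6S,7R)-4-nonadecyl-6-(triisopropylsilyloxy)non-1-ene-4,7,8-triol, both C4 epimers | C=CCC(O)(CCCCCCCCCCCCCCCCCCC)C[C@H](O[Si](C(C)C)(C(C)C)C(C)C)[C@H](O)CO
F3 | step 9 | cyclic 7,8-thiocarbonate of F2, both C4 epimers | C=CCC(O)(CCCCCCCCCCCCCCCCCCC)C[C@H](O[Si](C(C)C)(C(C)C)C(C)C)[C@H]1COC(=S)O1
F4 | step 9 | (6S)-4-nonadecyl-6-(triisopropylsilyloxy)octa-1,7-dien-4-ol, both C4 epimers | C=CCC(O)(CCCCCCCCCCCCCCCCCCC)C[C@H](O[Si](C(C)C)(C(C)C)C(C)C)C=C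
F5 | step 9 | (1R,5S)-1-nonadecyl-5-(triisopropylsilyloxy)cyclohex-3-en-1-ol, trans epimer of 13 | CCCCCCCCCCCCCCCCCCC[C@@]1(O)CC=C[C@@H](O[Si](C(C)C)(C(C)C)C(C)C)C1
F6 | step 8 | (4S,5R)-5-ethenyl-4-(triisopropylsilyloxy)oxolan-2-ol, anomeric mixture | OC1C[C@H](O[Si](C(C)C)(C(C)C)C(C)C)[C@@H](C=C)O1
F7 | step 8 | (4S,5R)-5-ethenyl-2-(phenylsulfanyl)-4-(triisopropylsilyloxy)oxolane, both anomers | S(c1ccccc1)C2C[C@H](O[Si](C(C)C)(C(C)C)C(C)C)[C@@H](C=C)O2
F8 | step 8 | (4S,5R)-2-(benzenesulfonyl)-5-ethenyl-4-(triisopropylsilyloxy)oxolane, both anomers | O=S(=O)(c1ccccc1)C2C[C@H](O[Si](C(C)C)(C(C)C)C(C)C)[C@@H](C=C)O2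
F9 | step 8 | (4S,5R)-2-(benzenesulfonyl)-5-ethenyl-2-nonadecyl-4-(triisopropylsilyloxy)oxolane, both anomers | CCCCCCCCCCCCCCCCCCCC1(S(=O)(=O)c2ccccc2)C[C@H](O[Si](C(C)C)(C(C)C)C(C)C)[C@@H](C=C)O1
F10 | step 7 | (3S,4R)-4-hydroxy-N-methoxy-N-methyl-3-(triisopropylsilyloxy)hex-5-enamide | CON(C)C(=O)C[C@H](O[Si](C(C)C)(C(C)C)C(C)C)[C@H](O)C=C
F11 | step 7 | (3S,4R)-N-methoxy-N-methyl-4-(triethylsilyloxy)-3-(triisopropylsilyloxy)hex-5-enamide | CON(C)C(=O)C[C@H](O[Si](C(C)C)(C(C)C)C(C)C)[C@H](O[Si](CC)(CC)CC)C=C
F12 | step 7 | (3R,4S)-3-(triethylsilyloxy)-4-(triisopropylsilyloxy)pentacos-1-en-6-one | CCCCCCCCCCCCCCCCCCCC(=O)C[C@H](O[Si](C(C)C)(C(C)C)C(C)C)[C@H](O[Si](CC)(CC)CC)C=C
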